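**Plan**

- Retrosynthesis: the ring C ether bonds O1–C2 and O1''–C2'' are cut first, then C4a–C8a and C4a''–C8a'' (both rings A), then C4–C4a and C4''–C4a'', and last the C2=C3 and C2''=C3'' bonds of a bis(arylidene)succinate. C3–C3'' is the central bond of succinic ester. Flavanone numbering is used; doubly primed atoms belong to the half with the 4-hydroxyphenyl ring.
- Forward: two Stobbe condensations attach the two rings B to diethyl succinate. Both ester groups then acylate the methyl carbon of 4-hydroxy-6-methyl-2-pyrone. Base isomerises both pyrones into rings A, rings C close last, and the benzyl ether is removed.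
- Enabling feature: each ring A (C4a, C5, C6, C7, C8, C8a) carries the acyl carbon C4 on C4a, between oxygens on C5 and C8a, with a third oxygen on C7. It is therefore a C-acylphloroglucinol, the Claisen product of a 3,5,7-trioxo acid chain, and such a chain is stable as a 4-hydroxy-6-(2-oxoalkyl)-2-pyrone.
- Stereochemistry: C2 and C2'' (both S) come from a catalyst-controlled oxa-Michael addition. C3 and C3'' (both S) come from kinetic protonation of the ring enols on the face opposite the new aryl group, which gives the 2,3-cis relationship in both halves. Nothing after that step is basic or acidic.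

Key step: step 6

Assumption: the sense of induction of a cinchona thiourea cannot be predicted with certainty for this substrate; the quinidine-derived catalyst is written, and its quinine-derived pseudoenantiomer replaces it if the 2R,2''R series should form.

**Route**

Step 1
Reactants: 1 diethyl succinate; 2 4-methoxybenzaldehyde
Product: 4 (E)-3-(ethoxycarbonyl)-4-(4-methoxyphenyl)but-3-enoic acid, via paraconate lactone 3 (not isolated)
Conditions: KOtBu, tBuOH, reflux; then aq HCl
Reagents that add atoms: none
Why: Stobbe condensation, in which the succinate enolate adds to the aldehyde, the alkoxide lactonises onto the distal ester and E1cB opening of lactone 3 gives the half-ester with the aryl group trans to the ester for steric reasons.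

Step 2
Reactants: 4 (E)-3-(ethoxycarbonyl)-4-(4-methoxyphenyl)but-3-enoic acid
Product: 5 diethyl (E)-2-(4-methoxybenzylidene)butanedioate
Conditions: EtOH, H2SO4 (cat.), reflux
Reagents that add atoms: ethanol, CCO
Why: Fischer esterification of the unhindered acetic acid arm, the standard way to prepare a Stobbe half-ester for a second condensation.

Step 3
Reactants: 5 diethyl (E)-2-(4-methoxybenzylidene)butanedioate; 6 4-(benzyloxy)benzaldehyde
Product: 8 (2E,3E)-4-[4-(benzyloxy)phenyl]-3-(ethoxycarbonyl)-2-(4-methoxybenzylidene)but-3-enoic acid, via arylidene lactone 7 (not isolated)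
Conditions: KOtBu, tBuOH, 60 °C; then aq HCl
Reagents that add atoms: none
Why: second Stobbe condensation at the only enolisable position (the CH2 group), with lactonisation onto the conjugated ester and E1cB opening placing the new aryl group trans to its ester, as in the classical route to fulgenic acids.

Step 4
Reactants: 8 (2E,3E)-4-[4-(benzyloxy)phenyl]-3-(ethoxycarbonyl)-2-(4-methoxybenzylidene)but-3-enoic acid
Product: 9 diethyl (2E,3E)-2-[4-(benzyloxy)benzylidene]-3-(4-methoxybenzylidene)butanedioate
Conditions: EtI, K2CO3, DMF, rt
Reagents that add atoms: iodoethane, CCI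
Why: SN2 O-alkylation of the carboxylate esterifies the hindered conjugated acid without acid, so the benzyl ether and the E,E-diene are left alone.

Step 5
Reactants: 9 diethyl (2E,3E)-2-[4-(benzyloxy)benzylidene]-3-(4-methoxybenzylidene)butanedioate; 10 4-hydroxy-6-methyl-2-pyrone
Product: 12 (3E,4E)-4-[4-(benzyloxy)benzylidene]-1,6-bis(4-hydroxy-2-oxo-2H-pyran-6-yl)-3-(4-methoxybenzylidene)hexane-2,5-dione, via pyrone dianion 11 (not isolated)
Conditions: 10 (5 equiv), LiN(iPr)2 (10 equiv), THF, −78 to −20 °C; then 9, −78 °C to rt; cold aq HCl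
Reagents that add atoms: none
Why: Claisen-type C-acylation of the pyrone dianion at its 6-methyl carbon by a diester that has no α-hydrogen, where carbonyl addition is expected over conjugate addition because the β-carbons bear electron-rich aryl groups and the α-carbons are fully substituted, and each new β-dicarbonyl unit is protected as its enolate until work-up.

Step 6
Reactants: 12 (3E,4E)-4-[4-(benzyloxy)benzylidene]-1,6-bis(4-hydroxy-2-oxo-2H-pyran-6-yl)-3-(4-methoxybenzylidene)hexane-2,5-dione
Product: 14 (2E,3E)-2-[4-(benzyloxy)benzylidene]-3-(4-methoxybenzylidene)-1,4-bis(2,4,6-trihydroxyphenyl)butane-1,4-dione, via bis(trioxo ester) 13 (not isolated)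
Conditions: Mg(OMe)2 (excess), MeOH, reflux, argon, dark; then 1 M HCl, 0 °C
Reagents that add atoms: none
Why: Proposed new method: methoxide adds to the C2 carbonyl of each 4-hydroxy-2-pyrone and opens it to the magnesium-chelated methyl 3,5,7-trioxo ester 13, whose most acidic carbon, the methylene between the former pyrone C6 carbonyl and the enone carbonyl (the future C4a or C4a''), attacks the ester carbon (the future C8a or C8a'') and, after loss of methoxide and enolisation, gives the 2,4,6-trihydroxyphenyl ketone. The closest known reaction type is the magnesium methoxide-induced recyclisation of simple 6-(2-oxoalkyl)-4-hydroxy-2-pyrones and 3,5,7-trioxo esters to acylphloroglucinols; new here is its twofold use on a cross-conjugated bis(arylidene) 1,4-diketone. Each ring A closes by a 6-exo-trig Claisen (Dieckmann-type) condensation, forming C4a–C8a in one half and C4a''–C8a'' in the other. No stereocentre is created, and the E,E-diene is the thermodynamic geometry, so reversible addition of methoxide to the enones does no harm. The selectivity needed is Claisen over aldol closure: attack of the ester-side methylene on the C4 ketone, which would lead to a resorcylate, is disfavoured because that ketone is α-branched, conjugated and held as a magnesium enolate chelate, and the same chelation keeps C4 and C4'' out of a cyclopentenone-forming aldol between the two halves. Because the step is an isomerisation, both rings A appear with all six hydroxyl groups free and the benzyl ether untouched.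

Step 7
Reactants: 14 (2E,3E)-2-[4-(benzyloxy)benzylidene]-3-(4-methoxybenzylidene)-1,4-bis(2,4,6-trihydroxyphenyl)butane-1,4-dione
Product: 15 (2S,3S)-3-[(2S,3S)-2-[4-(benzyloxy)phenyl]-5,7-dihydroxy-4-oxo-3,4-dihydro-2H-chromen-3-yl]-5,7-dihydroxy-2-(4-methoxyphenyl)-2,3-dihydro-4H-chromen-4-one (O-benzylsikokianin A)
Conditions: 9-amino-9-deoxy-epi-quinidine 3,5-bis(trifluoromethyl)phenyl thiourea (20 mol%), THF–toluene 1:3, −20 °C; filtration through silica
Reagents that add atoms: none
Why: Proposed new method: the quinuclidine nitrogen deprotonates an ortho hydroxyl of each acylphloroglucinol while the thiourea binds the enone carbonyl, so each phenoxide adds 6-endo-trig to one face of its arylidene carbon (catalyst control, 2S and 2''S), and the ring enol so formed, whose new aryl group sits pseudoaxial to avoid allylic strain with the C3 substituent, is protonated at C3 on the face opposite that aryl group (substrate control, 3S and 3''S, hence 2,3-cis in both halves); the closest known reaction type is the cinchona thiourea-catalysed enantioselective oxa-Michael cyclisation of activated 2'-hydroxychalcones to flavanones, together with anti-selective trapping of the intermediate enol.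

Step 8
Reactants: 15 O-benzylsikokianin A
Product: 16 sikokianin A [(2S,3S)-3-[(2S,3S)-5,7-dihydroxy-2-(4-hydroxyphenyl)-4-oxo-3,4-dihydro-2H-chromen-3-yl]-5,7-dihydroxy-2-(4-methoxyphenyl)-2,3-dihydro-4H-chromen-4-one]
Conditions: H2 (1 atm), 10% Pd/C, EtOAc, rt
Reagents that add atoms: none
Why: catalytic hydrogenolysis of the aryl benzyl ether under neutral conditions, which neither enolise C3 and C3'' nor open ring C, so the four stereocentres are untouched.

**Compound list**

1 | diethyl succinate | CCOC(=O)CCC(=O)OCC | starting material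
2 | 4-methoxybenzaldehyde | COc1ccc(C=O)cc1 | starting material
3 | ethyl 2-(4-methoxyphenyl)-5-oxooxolane-3-carboxylate (paraconate lactone, mixture of diastereomers) | CCOC(=O)C1CC(=O)OC1c1ccc(OC)cc1 | intermediate
4 | (E)-3-(ethoxycarbonyl)-4-(4-methoxyphenyl)but-3-enoic acid | CCOC(=O)/C(CC(=O)O)=C/c1ccc(OC)cc1 | intermediate
5 | diethyl (E)-2-(4-methoxybenzylidene)butanedioate | CCOC(=O)/C(CC(=O)OCC)=C/c1ccc(OC)cc1 | intermediate
6 | 4-(benzyloxy)benzaldehyde | O=Cc1ccc(OCc2ccccc2)cc1 | starting material
7 | ethyl 2-[4-(benzyloxy)phenyl]-4-[(E)-4-methoxybenzylidene]-5-oxooxolane-3-carboxylate (arylidene lactone, mixture of diastereomers) | O=C1OC(c2ccc(OCc3ccccc3)cc2)C(C(=O)OCC)/C1=C\c1ccc(OC)cc1 | intermediate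
8 | (2E,3E)-4-[4-(benzyloxy)phenyl]-3-(ethoxycarbonyl)-2-(4-methoxybenzylidene)but-3-enoic acid | COc1ccc(/C=C(/C(=O)O)C(=C/c2ccc(OCc3ccccc3)cc2)\C(=O)OCC)cc1 | intermediate
9 | diethyl (2E,3E)-2-[4-(benzyloxy)benzylidene]-3-(4-methoxybenzylidene)butanedioate | COc1ccc(/C=C(/C(=O)OCC)C(=C/c2ccc(OCc3ccccc3)cc2)\C(=O)OCC)cc1 | intermediate
10 | 4-hydroxy-6-methyl-2-pyrone | Cc1cc(O)cc(=O)o1 | starting material
11 | dilithium salt of 4-hydroxy-6-methyl-2-pyrone (O,C-dianion) | [Li+].[Li+].[CH2-]c1cc([O-])cc(=O)o1 | intermediate
12 | (3E,4E)-4-[4-(benzyloxy)benzylidene]-1,6-bis(4-hydroxy-2-oxo-2H-pyran-6-yl)-3-(4-methoxybenzylidene)hexane-2,5-dione | COc1ccc(/C=C(/C(=O)Cc2cc(O)cc(=O)o2)C(=C/c2ccc(OCc3ccccc3)cc2)\C(=O)Cc2cc(O)cc(=O)o2)cc1 | intermediate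
13 | dimethyl (8E,9E)-9-[4-(benzyloxy)benzylidene]-8-(4-methoxybenzylidene)-3,5,7,10,12,14-hexaoxohexadecanedioate (present as magnesium enolates) | COc1ccc(/C=C(/C(=O)CC(=O)CC(=O)CC(=O)OC)C(=C/c2ccc(OCc3ccccc3)cc2)\C(=O)CC(=O)CC(=O)CC(=O)OC)cc1 | intermediate
14 | (2E,3E)-2-[4-(benzyloxy)benzylidene]-3-(4-methoxybenzylidene)-1,4-bis(2,4,6-trihydroxyphenyl)butane-1,4-dione | COc1ccc(/C=C(/C(=O)c2c(O)cc(O)cc2O)C(=C/c2ccc(OCc3ccccc3)cc2)\C(=O)c2c(O)cc(O)cc2O)cc1 | intermediate
15 | (2S,3S)-3-[(2S,3S)-2-[4-(benzyloxy)phenyl]-5,7-dihydroxy-4-oxo-3,4-dihydro-2H-chromen-3-yl]-5,7-dihydroxy-2-(4-methoxyphenyl)-2,3-dihydro-4H-chromen-4-one (O-benzylsikokianin A) | COc1ccc([C@H]2Oc3cc(O)cc(O)c3C(=O)[C@H]2[C@@H]2C(=O)c3c(O)cc(O)cc3O[C@@H]2c2ccc(OCc3ccccc3)cc2)cc1 | intermediate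
16 | sikokianin A, (2S,3S,2''S,3''S), both flavanone units 2,3-cis | COc1ccc([C@H]2Oc3cc(O)cc(O)c3C(=O)[C@H]2[C@@H]2C(=O)c3c(O)cc(O)cc3O[C@@H]2c2ccc(O)cc2)cc1 | target

**Step count and risks**

Total steps: 8. Longest linear sequence: 8 steps, from diethyl succinate 1 to 16.

Steps most likely to fail:

1. Step 7. The catalyst may discriminate poorly between the faces of a non-activated, α-branched enone, and uncatalysed closure of the free polyphenol may compete. The amine base may also epimerise C3 and C3'' or reopen ring C, which would drift the product toward the 2,3-trans series. The fallback gives up catalyst control and resolves instead. It sets out from 14: NaOAc in EtOH at 0 °C (classical base-mediated chalcone-to-flavanone closure under kinetic protonation) would give the O-benzyl biflavanone stereoisomer mixture F1. The racemic cis,cis pair would be separated from the trans-containing isomers on silica and its enantiomers resolved by preparative HPLC on a cellulose tris(3,5-dimethylphenylcarbamate) phase, which returns the route to 15.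

2. Step 6. Pyrone opening may stop halfway, closure may take the aldol course to resorcylates, the two halves may condense with each other, or methoxide may add irreversibly to the enones. Ring C may also close prematurely on acidification; such material would be reopened with cold aqueous KOH and re-acidified at 0 °C. The fallback builds rings A from a preformed phloroglucinol and sets out from 9. Me(MeO)NH·HCl and iPrMgCl in THF at −20 °C would convert the diester into the bis(N-methoxy-N-methylamide) F2. The known ether 1,3,5-tris(methoxymethoxy)benzene would be lithiated with n-BuLi in THF at 0 °C to 2,4,6-tris(methoxymethoxy)phenyllithium F3, which adds twice to F2 to give the hexakis(methoxymethyl) bis-chalcone F4. HCl in MeOH at 40 °C would remove the six acetal groups and return the route to 14.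

3. Step 5. The dianion may add in the conjugate sense, the second acylation at the hindered ester may stall, or proton transfer from the first-formed β-dicarbonyl unit may consume the dianion. The fallback replaces acylation by aldol addition and oxidation and sets out from 9. iBu2AlH in CH2Cl2 at −78 °C would give the diol F5, and MnO2 in CH2Cl2 the dialdehyde F6. Dianion 11 would add to both formyl groups (the known aldol reaction of this dianion with aldehydes) to give the bis(β-hydroxyalkyl)pyrone F7 as a mixture of diastereomers. Oxidation of the two allylic carbinols with MnO2 or Dess–Martin periodinane returns the route to 12.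

**Further compounds**

F1 | step 7 | O-benzyl biflavanone, mixture of stereoisomers at C2, C3, C2'' and C3'' | COc1ccc(C2Oc3cc(O)cc(O)c3C(=O)C2C2C(=O)c3c(O)cc(O)cc3OC2c2ccc(OCc3ccccc3)cc2)cc1
F2 | step 6 | (2E,3E)-2-[4-(benzyloxy)benzylidene]-N1,N4-dimethoxy-3-(4-methoxybenzylidene)-N1,N4-dimethylbutanediamide | COc1ccc(/C=C(/C(=O)N(C)OC)C(=C/c2ccc(OCc3ccccc3)cc2)\C(=O)N(C)OC)cc1
F3 | step 6 | 2,4,6-tris(methoxymethoxy)phenyllithium | [Li]c1c(OCOC)cc(OCOC)cc1OCOC
F4 | step 6 | (2E,3E)-2-[4-(benzyloxy)benzylidene]-3-(4-methoxybenzylidene)-1,4-bis[2,4,6-tris(methoxymethoxy)phenyl]butane-1,4-dione | COc1ccc(/C=C(/C(=O)c2c(OCOC)cc(OCOC)cc2OCOC)C(=C/c2ccc(OCc3ccccc3)cc2)\C(=O)c2c(OCOC)cc(OCOC)cc2OCOC)cc1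
F5 | step 5 | (2E,3E)-2-[4-(benzyloxy)benzylidene]-3-(4-methoxybenzylidene)butane-1,4-diol | COc1ccc(/C=C(/CO)C(=C/c2ccc(OCc3ccccc3)cc2)\CO)cc1
F6 | step 5 | (2E,3E)-2-[4-(benzyloxy)benzylidene]-3-(4-methoxybenzylidene)butanedial | COc1ccc(/C=C(/C=O)C(=C/c2ccc(OCc3ccccc3)cc2)\C=O)cc1
F7 | step 5 | 6,6'-[(3E,4E)-4-[4-(benzyloxy)benzylidene]-2,5-dihydroxy-3-(4-methoxybenzylidene)hexane-1,6-diyl]bis(4-hydroxy-2H-pyran-2-one), mixture of diastereomers | COc1ccc(/C=C(/C(O)Cc2cc(O)cc(=O)o2)C(=C/c2ccc(OCc3ccccc3)cc2)\C(O)Cc2cc(O)cc(=O)o2)cc1
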